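Ring B is opened between C14 and C15, adjacent ring atoms that are both carbonyl carbons in an acyclic keto-aldehyde. A chiral triazolylidene carbene turns the C15 aldehyde into an acyl anion equivalent that adds to the C14 methyl ketone, so one operation forms C14–C15, closes the cyclohexane and sets the C14 carbinol centre cis to the C11 side chain. The precursor is (3S)-3-ethynyl-6-oxoheptanal carrying a triisopropylsilyl cap on the alkyne. Directed reduction, carboalumination–iodination and bromide inversion at C15 then give an (E)-iodoalkene bromohydrin, which is joined by Suzuki coupling to the bromo-oxane boronate made from (R)-linalool.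

Key step: step 4

Numbering: oxane O1, C2 (Me, dienyl), C3, C4, C5 (Br), C6 (Me2); diene C7=C8–C9=C10 (Me on C10); cyclohexane (ring B) C11 (H), C12, C13, C14 (Me, OH), C15 (Br), C16.

Target configuration used for planning: C2 R, C5 S, C11 S, C14 R, C15 S, 7E,9E. In ring B the C11 side chain, the C14 hydroxyl and the C15 bromine lie on one face. In the oxane the C5 bromine is trans to the C2 dienyl group. The silyl cap on the alkyne is the only change to the key-step precursor: it arrives with the alkyne, removes the acidic C–H and makes the small intermediates non-volatile.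

Assumption: the antipodes written for the ligand in step 2 and for the triazolium salt in step 4 are those expected to give the stated configurations; if a first run shows the opposite sense, the mirror-image ligand or catalyst is used and nothing else changes.

Step 1
Reactants: 1 2-methylhexa-1,5-diene; 2 (2E)-but-2-enal
Product: 3 (2E)-6-methylhepta-2,6-dienal
Conditions: second-generation Hoveyda–Grubbs catalyst (2 mol%), 2 (5 equiv), CH2Cl2, 40 °C
Reagents that add atoms: none
Why: Olefin cross-metathesis between the monosubstituted alkene of 1 and the enal should be selective because the 1,1-disubstituted alkene is too hindered to enter the cycle, and the conjugated product forms as the favoured E isomer.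

Step 2
Reactants: 3 (2E)-6-methylhepta-2,6-dienal; 4 ethynyltri(propan-2-yl)silane
Product: 5 (3S)-6-methyl-3-{[tri(propan-2-yl)silyl]ethynyl}hept-6-enal
Conditions: [Rh(OAc)(C2H4)2]2 (2.5 mol%), (R)-DTBM-SEGPHOS (6 mol%), MeOH, 40 °C
Reagents that add atoms: none
Why: Rhodium-catalysed asymmetric conjugate alkynylation of an enal, in which the bulky silyl group suppresses alkyne dimerisation, the chiral bisphosphine–rhodium alkynyl adds to one enantioface of the enal to set C11 as (S), and methanol protonates the enolate, which has no ketone within reach because that group is still masked as the 1,1-disubstituted alkene.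

Step 3
Reactants: 5 (3S)-6-methyl-3-{[tri(propan-2-yl)silyl]ethynyl}hept-6-enal
Product: 7 (3S)-6-oxo-3-{[tri(propan-2-yl)silyl]ethynyl}heptanal, via ozonide 6 (not isolated)
Conditions: O3, CH2Cl2, −78 °C, Sudan red 7B as end-point dye; then PPh3, −78 → 23 °C
Reagents that add atoms: ozone [O-][O+]=O
Why: Ozonolysis with reductive work-up cleaves the electron-rich 1,1-disubstituted alkene much faster than the silyl-capped alkyne, unmasking the methyl ketone without touching the C11 centre.

Step 4
Reactants: 7 (3S)-6-oxo-3-{[tri(propan-2-yl)silyl]ethynyl}heptanal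
Product: 8 (2R,5S)-2-hydroxy-2-methyl-5-{[tri(propan-2-yl)silyl]ethynyl}cyclohexan-1-one
Conditions: (5aR,10bS)-2-(pentafluorophenyl)-5a,10b-dihydro-4H,6H-indeno[2,1-b][1,2,4]triazolo[4,3-d][1,4]oxazin-2-ium tetrafluoroborate (15 mol%), Et3N (15 mol%), toluene (0.05 M), 23 °C
Reagents that add atoms: none
Why: The triazolylidene freed by the amine adds to the C15 aldehyde and proton transfer gives the enaminol (Breslow intermediate), whose nucleophilic C15 attacks the C14 ketone while its hydroxyl proton passes to the ketone oxygen; collapse of the adduct releases the carbene and the α-hydroxy ketone. The closest known reaction type is the intramolecular crossed aldehyde–ketone benzoin cyclisation under chiral aminoindanol-derived triazolylidene catalysis, for which purely aliphatic methyl ketones are known but less selective substrates. Ring B closes in the 6-exo-trig mode by formation of C14–C15. The new C14 centre (R, hydroxyl cis to the C11 alkynyl group) is set by the chiral carbene, which directs the enaminol to the Si face of the ketone, reinforced by a chair-like closure with the C11 substituent and the C14 methyl group equatorial. The step needs donor/acceptor chemoselectivity and freedom from aldol closure: only the aldehyde can form the enaminol, only the ketone is placed to accept it through a six-membered ring, and catalytic weak base at high dilution keeps enolisation and intermolecular benzoin slow. C11 is β to both carbonyl groups and carries no acidic hydrogen, and the silyl cap removes the acidic alkyne C–H, so the existing centre survives.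

Step 5
Reactants: 8 (2R,5S)-2-hydroxy-2-methyl-5-{[tri(propan-2-yl)silyl]ethynyl}cyclohexan-1-one
Product: 9 (1R,2R,4S)-1-methyl-4-{[tri(propan-2-yl)silyl]ethynyl}cyclohexane-1,2-diol
Conditions: Me4NBH(OAc)3 (5 equiv), MeCN/AcOH, −30 → 0 °C
Reagents that add atoms: none
Why: Hydroxyl-directed triacetoxyborohydride reduction (Saksena–Evans type), in which the tertiary C14 hydroxyl exchanges onto boron and delivers hydride to C15 from its own face, so the new secondary hydroxyl should come out trans to it (C15 R, trans-diaxial diol), as required for a later single inversion.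

Step 6
Reactants: 9 (1R,2R,4S)-1-methyl-4-{[tri(propan-2-yl)silyl]ethynyl}cyclohexane-1,2-diol
Product: 10 (1R,2R,4S)-4-ethynyl-1-methylcyclohexane-1,2-diol
Conditions: Bu4NF (1.5 equiv), THF, 0 → 23 °C
Reagents that add atoms: none
Why: Fluoride-induced protodesilylation of the alkynylsilane frees the terminal alkyne, and the diol carries nothing that is labile to fluoride or to the mildly basic medium.

Step 7
Reactants: 10 (1R,2R,4S)-4-ethynyl-1-methylcyclohexane-1,2-diol
Product: 12 (1R,2R,4S)-4-[(1E)-1-iodoprop-1-en-2-yl]-1-methylcyclohexane-1,2-diol, via alkenylalane 11 (not isolated)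
Conditions: AlMe3 (5 equiv), Cp2ZrCl2 (20 mol%), CH2Cl2, 0 → 23 °C; then I2, THF, −30 °C; aq. K2CO3
Reagents that add atoms: trimethylaluminium C[Al](C)C; iodine II
Why: Zirconium-catalysed carboalumination (Negishi) adds methyl and aluminium syn across the terminal alkyne with aluminium on the terminal carbon, and iodinolysis with retention gives the (E)-iodoalkene, the two hydroxyls being carried as aluminium alkoxides by the excess AlMe3.

Step 8
Reactants: 12 (1R,2R,4S)-4-[(1E)-1-iodoprop-1-en-2-yl]-1-methylcyclohexane-1,2-diol
Product: 14 (1R,2R,5S)-5-[(1E)-1-iodoprop-1-en-2-yl]-2-methyl-2-[(trimethylsilyl)oxy]cyclohexyl chloromethanesulfonate, via hydroxy sulfonate 13 (not isolated)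
Conditions: ClCH2SO2Cl (1.2 equiv), 2,6-lutidine (4 equiv), CH2Cl2, 0 °C; then Me3SiOTf (1.5 equiv), −78 °C
Reagents that add atoms: chloromethanesulfonyl chloride ClCS(=O)(=O)Cl; trimethylsilyl trifluoromethanesulfonate C[Si](C)(C)OS(=O)(=O)C(F)(F)F
Why: Chemoselective sulfonylation, since the secondary C15 hydroxyl reacts with the sulfonyl chloride while the tertiary C14 hydroxyl does not, and silylation of the latter in the same flask by the stronger silyl triflate blocks later epoxide closure onto C15.

Step 9
Reactants: 14 (1R,2R,5S)-5-[(1E)-1-iodoprop-1-en-2-yl]-2-methyl-2-[(trimethylsilyl)oxy]cyclohexyl chloromethanesulfonate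
Product: 16 (1R,2S,4S)-2-bromo-4-[(1E)-1-iodoprop-1-en-2-yl]-1-methylcyclohexan-1-ol, via bromo silyl ether 15 (not isolated)
Conditions: Bu4NBr (4 equiv), toluene, 80 °C; then 1 M HCl, THF, 0 °C
Reagents that add atoms: tetrabutylammonium bromide CCCC[N+](CCCC)(CCCC)CCCC.[Br-]
Why: SN2 displacement of the axial chloromethanesulfonate, a leaving group far more reactive than mesylate, by weakly basic bromide inverts C15 to the equatorial (S)-bromide cis to the C14 oxygen, and brief aqueous acid then cleaves the tertiary trimethylsilyl ether.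

Step 10
Reactants: 17 (3R)-3,7-dimethylocta-1,6-dien-3-ol, (R)-(−)-linalool
Product: 18 (3S,6R)-3-bromo-6-ethenyl-2,2,6-trimethyloxane
Conditions: 2,4,4,6-tetrabromocyclohexa-2,5-dien-1-one (1.1 equiv), CH2Cl2, −20 → 23 °C; chromatography
Reagents that add atoms: 2,4,4,6-tetrabromocyclohexa-2,5-dien-1-one O=C1C(Br)=CC(Br)(Br)C=C1Br
Why: Bromoetherification, in which the bromonium ion of the trisubstituted alkene is opened by the tertiary hydroxyl at the more substituted carbon (6-endo, Markovnikov) through a chair with bromine equatorial, C2 keeps the configuration of linalool, and because methyl and vinyl compete for the equatorial site at C2 both C5 epimers are expected, of which the (2R,5S) isomer in target numbering (bromine trans to vinyl) is separated and taken on.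

Step 11
Reactants: 18 (3S,6R)-3-bromo-6-ethenyl-2,2,6-trimethyloxane
Product: 20 (2R,5S)-5-bromo-2,6,6-trimethyloxane-2-carbaldehyde, via ozonide 19 (not isolated)
Conditions: O3, CH2Cl2, −78 °C; then PPh3, −78 → 23 °C
Reagents that add atoms: ozone [O-][O+]=O
Why: Ozonolysis with reductive work-up cleaves the only alkene to the aldehyde, whose quaternary α-carbon cannot epimerise.

Step 12
Reactants: 20 (2R,5S)-5-bromo-2,6,6-trimethyloxane-2-carbaldehyde; 21 2-(dichloromethyl)-4,4,5,5-tetramethyl-1,3,2-dioxaborolane
Product: 22 2-[(E)-2-[(2R,5S)-5-bromo-2,6,6-trimethyloxan-2-yl]ethenyl]-4,4,5,5-tetramethyl-1,3,2-dioxaborolane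
Conditions: CrCl2 (8 equiv), LiI (4 equiv), THF, 23 °C
Reagents that add atoms: none
Why: Takai–Utimoto boryl olefination, in which the geminal dichromium species formed from the dihalomethylboronate adds to the aldehyde and eliminates to the (E)-alkenylboronate, E selectivity being highest with α-branched aldehydes, while unactivated secondary alkyl bromides are not expected to be reduced by CrCl2 in THF at this temperature.

Step 13
Reactants: 16 (1R,2S,4S)-2-bromo-4-[(1E)-1-iodoprop-1-en-2-yl]-1-methylcyclohexan-1-ol; 22 2-[(E)-2-[(2R,5S)-5-bromo-2,6,6-trimethyloxan-2-yl]ethenyl]-4,4,5,5-tetramethyl-1,3,2-dioxaborolane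
Product: 23 (1R,2S,4S)-2-bromo-4-[(2E,4E)-5-[(2R,5S)-5-bromo-2,6,6-trimethyloxan-2-yl]penta-2,4-dien-2-yl]-1-methylcyclohexan-1-ol
Conditions: Pd(dppf)Cl2 (10 mol%), Ph3As (20 mol%), Cs2CO3 (3 equiv), DMF/THF/H2O, 23 °C
Reagents that add atoms: none
Why: Suzuki–Miyaura coupling, in which zerovalent palladium inserts into the alkenyl C–I bond far faster than into the unactivated secondary C–Br bonds and transmetalation and reductive elimination proceed with retention at both alkenes to give the (7E,9E)-diene, the mild carbonate base leaving the bromohydrin and the free tertiary hydroxyl untouched.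

Compound list
1 | 2-methylhexa-1,5-diene | C=C(C)CCC=C | starting material
2 | (2E)-but-2-enal | C/C=C/C=O | starting material
3 | (2E)-6-methylhepta-2,6-dienal | C=C(C)CC/C=C/C=O | intermediate
4 | ethynyltri(propan-2-yl)silane | C#C[Si](C(C)C)(C(C)C)C(C)C | starting material
5 | (3S)-6-methyl-3-{[tri(propan-2-yl)silyl]ethynyl}hept-6-enal | CC(C)[Si](C#C[C@H](CC=O)CCC(C)=C)(C(C)C)C(C)C | intermediate
6 | (3S)-5-(3-methyl-1,2,4-trioxolan-3-yl)-3-{[tri(propan-2-yl)silyl]ethynyl}pentanal, ozonide of 5, not isolated | CC(C)[Si](C#C[C@H](CC=O)CCC1(C)OCOO1)(C(C)C)C(C)C | intermediate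
7 | (3S)-6-oxo-3-{[tri(propan-2-yl)silyl]ethynyl}heptanal | CC(C)[Si](C#C[C@H](CC=O)CCC(C)=O)(C(C)C)C(C)C | intermediate
8 | (2R,5S)-2-hydroxy-2-methyl-5-{[tri(propan-2-yl)silyl]ethynyl}cyclohexan-1-one | CC(C)[Si](C#C[C@H]1CC[C@@](C)(O)C(=O)C1)(C(C)C)C(C)C | intermediate
9 | (1R,2R,4S)-1-methyl-4-{[tri(propan-2-yl)silyl]ethynyl}cyclohexane-1,2-diol | CC(C)[Si](C#C[C@H]1CC[C@@](C)(O)[C@H](O)C1)(C(C)C)C(C)C | intermediate
10 | (1R,2R,4S)-4-ethynyl-1-methylcyclohexane-1,2-diol | C#C[C@H]1CC[C@@](C)(O)[C@H](O)C1 | intermediate
11 | (E)-alkenyl(dimethyl)alane of 10 with both hydroxyls as dimethylaluminium alkoxides, not isolated | C/C(=C\[Al](C)C)[C@H]1CC[C@@](C)(O[Al](C)C)[C@H](O[Al](C)C)C1 | intermediate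
12 | (1R,2R,4S)-4-[(1E)-1-iodoprop-1-en-2-yl]-1-methylcyclohexane-1,2-diol | C/C(=C\I)[C@H]1CC[C@@](C)(O)[C@H](O)C1 | intermediate
13 | (1R,2R,5S)-2-hydroxy-5-[(1E)-1-iodoprop-1-en-2-yl]-2-methylcyclohexyl chloromethanesulfonate, not isolated | C/C(=C\I)[C@H]1CC[C@@](C)(O)[C@H](OS(=O)(=O)CCl)C1 | intermediate
14 | (1R,2R,5S)-5-[(1E)-1-iodoprop-1-en-2-yl]-2-methyl-2-[(trimethylsilyl)oxy]cyclohexyl chloromethanesulfonate | C/C(=C\I)[C@H]1CC[C@@](C)(O[Si](C)(C)C)[C@H](OS(=O)(=O)CCl)C1 | intermediate
15 | {[(1R,2S,4S)-2-bromo-4-[(1E)-1-iodoprop-1-en-2-yl]-1-methylcyclohexyl]oxy}(trimethyl)silane, not isolated | C/C(=C\I)[C@H]1CC[C@@](C)(O[Si](C)(C)C)[C@@H](Br)C1 | intermediate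
16 | (1R,2S,4S)-2-bromo-4-[(1E)-1-iodoprop-1-en-2-yl]-1-methylcyclohexan-1-ol | C/C(=C\I)[C@H]1CC[C@@](C)(O)[C@@H](Br)C1 | intermediate
17 | (3R)-3,7-dimethylocta-1,6-dien-3-ol, (R)-(−)-linalool | C=C[C@@](O)(C)CCC=C(C)C | starting material
18 | (3S,6R)-3-bromo-6-ethenyl-2,2,6-trimethyloxane | C=C[C@@]1(C)CC[C@H](Br)C(C)(C)O1 | intermediate
19 | 3-[(2R,5S)-5-bromo-2,6,6-trimethyloxan-2-yl]-1,2,4-trioxolane, ozonide of 18, not isolated | C1(OCOO1)[C@@]2(C)CC[C@H](Br)C(C)(C)O2 | intermediate
20 | (2R,5S)-5-bromo-2,6,6-trimethyloxane-2-carbaldehyde | O=C[C@@]1(C)CC[C@H](Br)C(C)(C)O1 | intermediate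
21 | 2-(dichloromethyl)-4,4,5,5-tetramethyl-1,3,2-dioxaborolane | ClC(Cl)B1OC(C)(C)C(C)(C)O1 | starting material
22 | 2-[(E)-2-[(2R,5S)-5-bromo-2,6,6-trimethyloxan-2-yl]ethenyl]-4,4,5,5-tetramethyl-1,3,2-dioxaborolane | CC1(C)OB(/C=C/[C@@]2(C)CC[C@H](Br)C(C)(C)O2)OC1(C)C | intermediate
23 | (1R,2S,4S)-2-bromo-4-[(2E,4E)-5-[(2R,5S)-5-bromo-2,6,6-trimethyloxan-2-yl]penta-2,4-dien-2-yl]-1-methylcyclohexan-1-ol | C/C(=C\C=C\[C@@]1(C)CC[C@H](Br)C(C)(C)O1)[C@H]1CC[C@@](C)(O)[C@@H](Br)C1 | target

Total step count: 13. Longest linear sequence: 10 (steps 1–9, then step 13); the oxane arm (steps 10–12) is three steps.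

Steps most likely to fail

Step 4. Facial selectivity at the C14 ketone may be poor, because a purely aliphatic methyl ketone is a weak substrate for the chiral carbene and the small alkynyl group anchors the chair only weakly. Base-induced aldol closure may also compete with carbene catalysis. The fallback sets out from 7 and comes back at 9, bypassing 8 and step 5. Intramolecular McMurry coupling of 7 (TiCl4, Zn, pyridine, THF, reflux, slow addition) should give (4S)-1-methyl-4-{[tri(propan-2-yl)silyl]ethynyl}cyclohex-1-ene F1. Shi epoxidation (fructose-derived ketone catalyst, KHSO5, K2CO3 buffer, MeCN/dimethoxymethane, 0 °C), with the catalyst antipode that oxidises the face anti to the alkynyl group, should give (1S,4S,6R)-1-methyl-4-{[tri(propan-2-yl)silyl]ethynyl}-7-oxabicyclo[4.1.0]heptane F2. Acid-catalysed hydrolysis (catalytic HClO4, THF/H2O, 0 → 23 °C) should open F2 at the tertiary carbon C14 in the trans-diaxial sense (Fürst–Plattner rule, as limonene oxide does). This places the C14 hydroxyl cis to the alkynyl group and leaves the C15 oxygen trans, which is diol 9.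

Step 9. Substitution at C15 may be slow because the carbon is flanked by the fully substituted C14. Elimination toward C16, or participation of the C14 oxygen with net retention, could then compete. The fallback sets out from 12 and comes back at 16, bypassing 13–15. SOCl2 and Et3N in CH2Cl2 at 0 °C should tie both oxygens into the trans-fused cyclic sulfite (3aR,6S,7aR)-6-[(1E)-1-iodoprop-1-en-2-yl]-3a-methylhexahydro-1,3,2-benzodioxathiole 2-oxide F3, as a mixture of sulfur epimers. LiBr in DMF at 90 °C should open the strained ring at the secondary carbon C15 with inversion, giving lithium (1R,2S,4S)-2-bromo-4-[(1E)-1-iodoprop-1-en-2-yl]-1-methylcyclohexyl sulfite F4. This loses its sulfite group on dilute acidic aqueous work-up to give 16. The C14 oxygen stays bound to sulfur until the C–Br bond exists, so it can neither close an epoxide nor participate.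

Step 12. Addition of the chromium carbenoid to the hindered α-alkoxy aldehyde may be sluggish, and excess CrCl2 may slowly reduce the C5 bromide. The fallback sets out from 18 (together with 16) and comes back at 23, bypassing steps 11–13. It is a ligand-free Heck coupling under phase-transfer conditions (Pd(OAc)2 10 mol%, Bu4NCl, K2CO3, DMF, 50 °C). The alkenylpalladium formed from 16 should add to the terminal carbon of the vinyl group of 18. Because C2 is quaternary, the only β-hydrogen is on C7, so elimination can give only the (7E)-diene, with the iodoalkene geometry retained. New compounds on this way: none F0.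

Further compounds
F1 | step 4 | (4S)-1-methyl-4-{[tri(propan-2-yl)silyl]ethynyl}cyclohex-1-ene | CC(C)[Si](C#C[C@H]1CCC(C)=CC1)(C(C)C)C(C)C
F2 | step 4 | (1S,4S,6R)-1-methyl-4-{[tri(propan-2-yl)silyl]ethynyl}-7-oxabicyclo[4.1.0]heptane | CC(C)[Si](C#C[C@H]1CC[C@]2(C)O[C@@H]2C1)(C(C)C)C(C)C
F3 | step 9 | (3aR,6S,7aR)-6-[(1E)-1-iodoprop-1-en-2-yl]-3a-methylhexahydro-1,3,2-benzodioxathiole 2-oxide | C/C(=C\I)[C@H]1CC[C@@]2(C)OS(=O)O[C@@H]2C1
F4 | step 9 | lithium (1R,2S,4S)-2-bromo-4-[(1E)-1-iodoprop-1-en-2-yl]-1-methylcyclohexyl sulfite | C/C(=C\I)[C@H]1CC[C@@](C)(OS(=O)[O-])[C@@H](Br)C1.[Li+]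
F0 | step 12 | none | none
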